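The 2,2-dimethylpyran ring of the chromene is cut at C2–C3 and C4–C4a. Ring oxygen O1, C2 with its two methyl groups and the neighbouring C8 hydroxyl are read as a masked catechol acetone ketal. Titanium tetrachloride opens 2,2-dimethyl-1,3-benzodioxole to an aryl oxocarbenium ion, which takes up ethyl vinyl ether as an acetylene equivalent in a formal [4+2] annulation, closes onto C4a and loses ethanol, giving the chromene and the free C8 hydroxyl in one operation. C6 is then borylated, a rhodium-catalysed asymmetric 1,4-addition to a chromone sets the (R) flavan centre, the ketone is removed, and a Claisen rearrangement moves a prenyl group from O8 to C7.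

Key step: step 1

Remark: locants O1 to C8a are those of the 2H-chromene unit of the target; compounds 1, 2, 8 and 13 are taken as commercial, and the flavan centre is (R) as drawn.

Step 1
Reactants: 1 2,2-dimethyl-1,3-benzodioxole; 2 ethyl vinyl ether
Product: 4 2,2-dimethyl-2H-chromen-8-ol, via 4-ethoxy-2,2-dimethylchroman-8-ol 3 (not isolated)
Conditions: TiCl4 (1.1 equiv), CH2Cl2, −78 °C, 15 min; 2 (1.1 equiv) added over 1 h; −78 → 0 °C; aq NaHCO3
Reagents that add atoms: none
Why: Proposed new method: TiCl4 should ionise one C–O bond of the ketal to a titanium aryloxide whose other oxygen carries the oxocarbenium ion ArO+=CMe2, the vinyl ether adds through its CH2 carbon (C2–C3 bond, Mukaiyama/Prins-type addition), the new ethoxycarbenium ion at C4 is attacked by the ring carbon ortho to the ether oxygen (C4–C4a bond, Friedel–Crafts), and the benzylic ethoxy group of 3 then ionises under the same Lewis acid with loss of a proton from C3. The closest known reaction type is the oxa-Povarov reaction (formal [4+2] of aryl oxocarbenium ions from mixed acetals with alkenes to chromans), together with Lewis acid ring-opening additions of π-nucleophiles to cyclic ketals and the acid-mediated cyclisation of 3-aryloxy acetals to 2H-chromenes; new here are the cyclic catechol ketal as oxocarbenium source and the ketone-derived gem-dimethyl cation. The pyran ring closes by 6-exo-trig attack of C4a on the pendant oxocarbenium carbon. No stereocentre remains, because the C4 ethoxy centre of 3 is lost on elimination. No choice between the two ketal oxygens is needed because 1 is C2v-symmetric and both ortho positions are equivalent; capture of the cation by the neighbouring aryloxide to a seven-membered acetal is reversible and should drain to the irreversible C–C closure, and slow addition of 2 to the pre-ionised ketal should limit vinyl ether oligomerisation.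

Step 2
Reactants: 4 2,2-dimethyl-2H-chromen-8-ol
Product: 7 2,2-dimethyl-6-(4,4,5,5-tetramethyl-1,3,2-dioxaborolan-2-yl)-2H-chromen-8-ol, via O-boryl ether 5 (not isolated), via O,6-diboryl chromene 6 (not isolated)
Conditions: [Ir(OMe)(cod)]2 (1.5 mol %), 4,4'-di-tert-butyl-2,2'-bipyridine (3 mol %), HBpin (1.1 equiv), B2pin2 (1.0 equiv), THF, rt → 60 °C; then MeOH
Reagents that add atoms: pinacolborane B1OC(C)(C)C(C)(C)O1 (O-boryl group of 5 and 6, lost on work-up); bis(pinacolato)diboron CC1(C)OB(OC1(C)C)B1OC(C)(C)C(C)(C)O1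
Why: Iridium-catalysed aromatic C–H borylation is sterically controlled, C6–H is the only ring C–H without an ortho substituent, and the phenol is masked in the flask as its O–Bpin ether, which also shields C7.

Step 3
Reactants: 8 7-hydroxy-4H-chromen-4-one
Product: 9 7-(methoxymethoxy)-4H-chromen-4-one
Conditions: MOMCl, i-Pr2NEt, CH2Cl2, 0 °C → rt
Reagents that add atoms: chloromethyl methyl ether COCCl
Why: Williamson-type O-alkylation of the phenol gives a base-stable MOM ether, so that the chromone is not deactivated as its phenoxide in step 4.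

Step 4
Reactants: 7 2,2-dimethyl-6-(4,4,5,5-tetramethyl-1,3,2-dioxaborolan-2-yl)-2H-chromen-8-ol; 9 7-(methoxymethoxy)-4H-chromen-4-one
Product: 10 (2R)-2-(8-hydroxy-2,2-dimethyl-2H-chromen-6-yl)-7-(methoxymethoxy)-2,3-dihydro-4H-chromen-4-one
Conditions: [RhCl(C2H4)2]2 (2.5 mol %), (R,R)-Ph-bod* [(1R,4R)-2,5-diphenylbicyclo[2.2.2]octa-2,5-diene] (5.5 mol %), aq KOH (0.5 equiv), dioxane/H2O 10:1, 40 °C; 9 (1.3 equiv)
Reagents that add atoms: none
Why: Hayashi–Miyaura rhodium-catalysed asymmetric 1,4-addition of the unhindered aryl boronate to the chromone, in which the chiral diene ligand controls aryl transfer to the Si face of C2 to set (R); the (R,R) ligand is chosen by analogy with its sense on cyclohexenone, and its antipode is used if the sense proves opposite.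

Step 5
Reactants: 10 (2R)-2-(8-hydroxy-2,2-dimethyl-2H-chromen-6-yl)-7-(methoxymethoxy)-2,3-dihydro-4H-chromen-4-one
Product: 11 N'-[(2R)-2-(8-hydroxy-2,2-dimethyl-2H-chromen-6-yl)-7-(methoxymethoxy)-2,3-dihydro-4H-chromen-4-ylidene]-4-methylbenzenesulfonohydrazide
Conditions: TsNHNH2 (1.2 equiv), MeOH, 50 °C
Reagents that add atoms: p-toluenesulfonyl hydrazide Cc1ccc(cc1)S(=O)(=O)NN
Why: Condensation of the aryl ketone with tosylhydrazide under near-neutral conditions should leave the C2 centre, the MOM ether and the chromene alkene untouched.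

Step 6
Reactants: 11 N'-[(2R)-2-(8-hydroxy-2,2-dimethyl-2H-chromen-6-yl)-7-(methoxymethoxy)-2,3-dihydro-4H-chromen-4-ylidene]-4-methylbenzenesulfonohydrazide
Product: 12 6-[(2R)-7-(methoxymethoxy)-3,4-dihydro-2H-chromen-2-yl]-2,2-dimethyl-2H-chromen-8-ol
Conditions: catecholborane (3 equiv), CHCl3, 0 °C → rt; NaOAc·3H2O, reflux
Reagents that add atoms: none
Why: Caglioti-type reductive deoxygenation of the tosylhydrazone with catecholborane (hydride addition to C=N, then loss of sulfinate and N2 from the diazene) turns C4 into CH2 without acid or hydrogenation, so the chromene alkene and the untouched C2 centre should survive.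

Step 7
Reactants: 13 2-methylbut-3-en-2-ol
Product: 14 methyl 2-methylbut-3-en-2-yl carbonate
Conditions: n-BuLi, THF, −78 °C; ClCO2Me, −78 °C → rt
Reagents that add atoms: methyl chloroformate COC(=O)Cl
Why: Acylation of the lithium alkoxide of the tertiary allylic alcohol gives the carbonate that serves as π-allyl precursor.

Step 8
Reactants: 12 6-[(2R)-7-(methoxymethoxy)-3,4-dihydro-2H-chromen-2-yl]-2,2-dimethyl-2H-chromen-8-ol; 14 methyl 2-methylbut-3-en-2-yl carbonate
Product: 15 (2R)-2-[2,2-dimethyl-8-(2-methylbut-3-en-2-yloxy)-2H-chromen-6-yl]-7-(methoxymethoxy)-3,4-dihydro-2H-chromene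
Conditions: Pd(PPh3)4 (5 mol %), 14 (1.5 equiv), THF, 0 °C → rt
Reagents that add atoms: none
Why: Tsuji–Trost O-allylation, in which the only free phenol (deprotonated by the methoxide released on decarboxylation) attacks the 1,1-dimethylallyl palladium complex at its more substituted terminus under kinetic control to give the tertiary aryl ether.

Step 9
Reactants: 15 (2R)-2-[2,2-dimethyl-8-(2-methylbut-3-en-2-yloxy)-2H-chromen-6-yl]-7-(methoxymethoxy)-3,4-dihydro-2H-chromene
Product: 17 6-[(2R)-7-(methoxymethoxy)-3,4-dihydro-2H-chromen-2-yl]-2,2-dimethyl-7-(3-methylbut-2-en-1-yl)-2H-chromen-8-ol, via ortho-dienone 16 (not isolated)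
Conditions: PhMe, 110 °C, sealed tube
Reagents that add atoms: none
Why: Aromatic Claisen rearrangement ([3,3]) of the 1,1-dimethylallyl aryl ether, in which C8a is blocked so the allyl unit is delivered with transposition to C7 as a normal prenyl group and the dienone tautomerises to the phenol.

Step 10
Reactants: 17 6-[(2R)-7-(methoxymethoxy)-3,4-dihydro-2H-chromen-2-yl]-2,2-dimethyl-7-(3-methylbut-2-en-1-yl)-2H-chromen-8-ol
Product: 18 (2R)-2-[8-hydroxy-2,2-dimethyl-7-(3-methylbut-2-en-1-yl)-2H-chromen-6-yl]-3,4-dihydro-2H-chromen-7-ol (CNP0175270.2)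
Conditions: HCl (cat.), MeOH, 40 °C
Reagents that add atoms: none
Why: Acid-catalysed acetal exchange removes the MOM ether as dimethoxymethane under conditions mild enough for the ortho-prenylphenol, the chromene and the flavan ether.

Compound list
1 | 2,2-dimethyl-1,3-benzodioxole | CC1(C)Oc2ccccc2O1 | starting material
2 | ethyl vinyl ether | C=COCC | starting material
3 | 4-ethoxy-2,2-dimethylchroman-8-ol (racemic) | CCOC1CC(C)(C)Oc2c(O)cccc12 | intermediate (not isolated)
4 | 2,2-dimethyl-2H-chromen-8-ol | CC1(C)C=Cc2cccc(O)c2O1 | intermediate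
5 | 2-[(2,2-dimethyl-2H-chromen-8-yl)oxy]-4,4,5,5-tetramethyl-1,3,2-dioxaborolane | CC1(C)C=Cc2cccc(OB3OC(C)(C)C(C)(C)O3)c2O1 | intermediate (not isolated)
6 | O,6-diboryl chromene (O–Bpin at C8, C–Bpin at C6) | CC1(C)C=Cc2cc(B3OC(C)(C)C(C)(C)O3)cc(OB4OC(C)(C)C(C)(C)O4)c2O1 | intermediate (not isolated)
7 | 2,2-dimethyl-6-(4,4,5,5-tetramethyl-1,3,2-dioxaborolan-2-yl)-2H-chromen-8-ol | CC1(C)C=Cc2cc(B3OC(C)(C)C(C)(C)O3)cc(O)c2O1 | intermediate
8 | 7-hydroxy-4H-chromen-4-one | O=c1ccoc2cc(O)ccc12 | starting material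
9 | 7-(methoxymethoxy)-4H-chromen-4-one | COCOc1ccc2c(c1)occc2=O | intermediate
10 | (2R)-2-(8-hydroxy-2,2-dimethyl-2H-chromen-6-yl)-7-(methoxymethoxy)-2,3-dihydro-4H-chromen-4-one | CC1(C)C=Cc2cc([C@H]3CC(=O)c4ccc(OCOC)cc4O3)cc(O)c2O1 | intermediate
11 | tosylhydrazone of 10 | CC1(C)C=Cc2cc([C@H]3CC(=NNS(=O)(=O)c5ccc(C)cc5)c4ccc(OCOC)cc4O3)cc(O)c2O1 | intermediate
12 | 6-[(2R)-7-(methoxymethoxy)-3,4-dihydro-2H-chromen-2-yl]-2,2-dimethyl-2H-chromen-8-ol | CC1(C)C=Cc2cc([C@H]3CCc4ccc(OCOC)cc4O3)cc(O)c2O1 | intermediate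
13 | 2-methylbut-3-en-2-ol | CC(C)(O)C=C | starting material
14 | methyl 2-methylbut-3-en-2-yl carbonate | COC(=O)OC(C)(C)C=C | intermediate
15 | (2R)-2-[2,2-dimethyl-8-(2-methylbut-3-en-2-yloxy)-2H-chromen-6-yl]-7-(methoxymethoxy)-3,4-dihydro-2H-chromene | CC1(C)C=Cc2cc([C@H]3CCc4ccc(OCOC)cc4O3)cc(OC(C)(C)C=C)c2O1 | intermediate
16 | 6-[(2R)-7-(methoxymethoxy)chroman-2-yl]-2,2-dimethyl-7-(3-methylbut-2-en-1-yl)-2H-chromen-8(7H)-one (ortho-dienone, C7 unspecified) | CC(C)=CCC1C(=O)C2=C(C=CC(C)(C)O2)C=C1[C@H]1CCc2ccc(OCOC)cc2O1 | intermediate (not isolated)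
17 | 6-[(2R)-7-(methoxymethoxy)-3,4-dihydro-2H-chromen-2-yl]-2,2-dimethyl-7-(3-methylbut-2-en-1-yl)-2H-chromen-8-ol | CC(C)=CCc1c([C@H]2CCc3ccc(OCOC)cc3O2)cc2c(c1O)OC(C)(C)C=C2 | intermediate
18 | (2R)-2-[8-hydroxy-2,2-dimethyl-7-(3-methylbut-2-en-1-yl)-2H-chromen-6-yl]-3,4-dihydro-2H-chromen-7-ol | CC(C)=CCc1c([C@H]2CCc3ccc(O)cc3O2)cc2c(c1O)OC(C)(C)C=C2 | target

Total step count: 10. Longest linear sequence: 8 steps (1, 2, 4, 5, 6, 8, 9, 10).

Steps most likely to fail

1. Step 1 (proposed new method). The vinyl ether may oligomerise cationically, or the cation may be held at oxygen as the seven-membered acetal, faster than the ring closes at carbon. Fallback with known chemistry, setting out from 1 and returning at 4: aqueous acid hydrolysis of 1 (HCl, THF/H2O) gives catechol F1; copper-catalysed mono-O-alkylation with 3-chloro-3-methylbut-1-yne (CuCl2 cat., DBU, MeCN, 0 °C, excess F1) gives 2-[(2-methylbut-3-yn-2-yl)oxy]phenol F2; heating in N,N-diethylaniline at 180 °C should trigger the aryl propargyl ether Claisen rearrangement, 1,5-hydrogen shift and oxa-6π electrocyclisation to 4.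

2. Step 2. Hydroboration or vinylic C–H borylation of the C3=C4 alkene may compete with arene borylation. Fallback, setting out from 3 and returning at 7: step 1 is quenched at −78 °C so that 3 is isolated. This alkene-free chroman is borylated under the conditions of step 2, through O-boryl ether F3 and diboryl chroman F4, to 4-ethoxy-2,2-dimethyl-6-(4,4,5,5-tetramethyl-1,3,2-dioxaborolan-2-yl)chroman-8-ol F5. Acid-catalysed elimination of ethanol (p-TsOH cat., toluene, 80 °C) then unmasks the chromene to give 7.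

3. Step 4. Transmetalation of the phenol-bearing pinacol boronate may be slow, with protodeboronation taking over, or facial selectivity on the chromone may be poor. Fallback, setting out from 7 and 9 and returning at 10: addition without a chiral ligand ([Rh(OH)(cod)]2, dioxane/H2O, 40 °C) gives racemic flavanone F6. Asymmetric transfer hydrogenation with dynamic kinetic resolution (RuCl(p-cymene)[(R,R)-TsDPEN], HCO2H/DBU, MeCN, 40 °C; the slower enantiomer racemises through reversible ring opening to the chalcone) should give (2R,4R)-cis-flavan-4-ol F7. Oxidation of the benzylic alcohol with MnO2 in CH2Cl2 returns enantioenriched 10.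

Further compounds
F1 | step 1 | catechol | Oc1ccccc1O
F2 | step 1 | 2-[(2-methylbut-3-yn-2-yl)oxy]phenol | C#CC(C)(C)Oc1ccccc1O
F3 | step 2 | 2-[(4-ethoxy-2,2-dimethylchroman-8-yl)oxy]-4,4,5,5-tetramethyl-1,3,2-dioxaborolane | CCOC1CC(C)(C)Oc2c(OB3OC(C)(C)C(C)(C)O3)cccc12
F4 | step 2 | O,6-diboryl 4-ethoxy-2,2-dimethylchroman | CCOC1CC(C)(C)Oc2c(OB3OC(C)(C)C(C)(C)O3)cc(B4OC(C)(C)C(C)(C)O4)cc12
F5 | step 2 | 4-ethoxy-2,2-dimethyl-6-(4,4,5,5-tetramethyl-1,3,2-dioxaborolan-2-yl)chroman-8-ol | CCOC1CC(C)(C)Oc2c(O)cc(B3OC(C)(C)C(C)(C)O3)cc12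
F6 | step 4 | racemic 2-(8-hydroxy-2,2-dimethyl-2H-chromen-6-yl)-7-(methoxymethoxy)-2,3-dihydro-4H-chromen-4-one | CC1(C)C=Cc2cc(C3CC(=O)c4ccc(OCOC)cc4O3)cc(O)c2O1
F7 | step 4 | (2R,4R)-2-(8-hydroxy-2,2-dimethyl-2H-chromen-6-yl)-7-(methoxymethoxy)-3,4-dihydro-2H-chromen-4-ol | CC1(C)C=Cc2cc([C@H]3C[C@@H](O)c4ccc(OCOC)cc4O3)cc(O)c2O1
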